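**Structural features**

Garcinisidone D is a depsidone: benzene rings A and B are joined by a diaryl ether oxygen and by an ester, which together close a central seven-membered dioxepinone ring. Ring A carbons are written a1–a6 (a1 lactone carbonyl, a2 OH, a3 prenyl, a4 pyran O, a5 pyran CH, a6 ether O) and ring B carbons b1–b6 (b1 ether O, b2 H, b3 OH, b4 pyran O, b5 pyran CH, b6 ester O); capital A with a number is kept for compounds of the alternatives. Each arene is fused to a 2,2-dimethyl-2H-pyran (a4–O–CMe2–CH=CH–a5 and b4–O–CMe2–CH=CH–b5). The molecule has no stereocentre and no stereogenic double bond, so nothing stereochemical has to be set or preserved. The fragile groups are the prenyl and chromene alkenes (acid, electrophilic oxidants, hydrogenation), the aryl ester (base, nucleophiles) and ring B, a 1,2,4,5-tetraoxygenated benzene that becomes an air-sensitive hydroquinone once the b3 and b6 oxygens are both free. The real difficulty is that ring A is hexasubstituted and its ether oxygen on a6 lies between two carbon substituents, while b1 has an oxygen neighbour on b6, so a substitution on finished arenes would be a doubly ortho-hindered coupling; in addition the four oxygens of ring B must be told apart. The key step uses the 1,3,5-oxygen pattern of ring A (a2, a4, a6) with the prenyl carbon a3 between two oxygens. A 3-aryloxy vinylketene and a siloxyalkyne assemble exactly this pattern, with the ether oxygen already bound to the future a6 before ring A exists and with a1 and a5 left as C–H for later use.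

**Logic of the disconnections**

33 to 32: the ester C–O bond between the a1 acyl carbon and the b6 oxygen is cut. The diaryl ether already holds the two rings, so the closure is intramolecular and only the b6 hydroxyl can reach the acyl carbon. The gain is loss of the medium ring. The demand is a neutral acyl activation under argon and at high dilution.

32 to 31 to 30: the b3 and b6 hydroxyls are masked as allyl ethers and the a1 carboxyl is traced back to a formyl group. This keeps ring B out of the hydroquinone oxidation level until the last two steps. The demand is an aldehyde oxidation that spares five alkenes, and a deallylation under neutral conditions.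

30 to 27 to 26 and 4: the ring A pyran is cut at a5–CH and O–CMe2, back to an aryl 1,1-dimethylpropargyl ether and then to the free a4 phenol. The gain is that a five-carbon unit and one ring are removed in two steps. The demand is etherification of the a4 hydroxyl in the presence of the a2 hydroxyl, and a rearrangement temperature below that of the allyl ethers.

26 to 25 to 24: the a1–CHO bond is cut and the a4 oxygen is returned to its silyl ether. While a4 is silylated only the a2 hydroxyl can direct, and a1 is its single free ortho position. The demand is an ortho-specific formylation.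

24 to 15 and 20: ring A is taken apart at a2–a3, a4–a5 and a1–a2. This removes the whole hexasubstituted ring and leaves the diaryl ether oxygen on an sp2 carbon of a four-membered ring. The demand is a regioselective ketene–alkyne union, governed by the polarity of 20.

15 to 14: the four-membered ring is cut into a two-carbon cumulene and the alkyne of 14. The gain is that ring B then carries only an O–C≡CH group. The demand is that the electron-rich alkyne reacts faster than the cumulene dimerises.

14 to 11 to 8 and 9: the O–C(sp) bond is traced to the phenol and 9 through the dichlorovinyl ether. The demand is a double elimination at low temperature that leaves the allyl ethers alone.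

8 to 5 to 3 and 4: the ring B pyran is cut at b5–CH and O–CMe2 in the same way as on ring A. The demand is a mono-etherification of a symmetric diol and a rearrangement that precedes that of the allyl ethers.

3 to 2 to 1: the two allyl–oxygen bonds are cut after re-oxidation to the quinone. The quinone itself distinguishes the b3/b6 pair (vinylogous acid hydroxyls) from the b1/b4 pair (carbonyls). The demand is etherification below the Claisen threshold of allyloxyquinones.

20 to 17 to 16: the alkyne carbon that becomes a3 is removed by reversing a one-carbon ester homologation, and the ester is traced to the acid. The demand is addition to an enolisable β,γ-unsaturated ester without deprotonating it.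

**Other disconnections considered**

Alternative 1: The cut is the acyl O–b6 bond, made while b6 still carries hydrogen. The precursor would be seco acid A1 (a2 oxygen as TBS ether, ring B with only the b1, b3 and b4 oxygens, b3-OH free). PhI(OAc)2 in hexafluoroisopropanol would oxidise the b3 phenol, the a1 carboxylate would add at the para carbon b6, and re-aromatisation would give lactone A2, one desilylation from the target.
- In its favour: ring B needs three oxygens instead of four, so no pairwise differentiation and no hydroquinone arise, the b3 phenol emerges free, and no allyl groups or palladium step are needed. On these points it is better than the chosen plan.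
- Against it: b1 has two ortho carbons, b2 (ortho to the b3 oxygen) and b6 (para), and the tethered carboxylate reaches both through the same ring size, so the site of C–O formation is not fixed. A2 is more electron-rich on ring B than A1 and could be oxidised further to a quinone. The prenyl and both chromene alkenes face an electrophilic iodane.
- Comparison: on structure it addresses the lactone and not the crowded ring A and its ether, which A1 still contains and which would need something like step 10 anyway. On mechanism its key bond has an open regiochemical question where step 17 has none. On step economy the end-game is about equal (formylation and oxidation at a1 remain) and the ring B preparation is shorter, a real advantage.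

Alternative 2: The cut is the a3–a4 bond, which opens ring A to keto diester A3. LDA would remove first the doubly activated a1 hydrogen and then an a3 hydrogen next to the ketone; the a3 carbanion would add to the a4 ester carbonyl, allyl alkoxide would leave, and enolisation would give benzoate A4.
- In its favour: a1 arrives at the carboxyl oxidation level, so formylation and chlorite oxidation disappear. The chain places a2, a3 and a4 unambiguously. No ynol ether, ketene gas or cyclobutenone is handled. It is shorter than the chosen plan by roughly two to three steps, and better on that point.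
- Equal: the a6 oxygen is also attached before ring A exists, and the a2 and a4 phenols of A4 are distinguished by chelation just as in 26.
- Against it: the β-aryloxy enoate of A3 is a vinylogous carbonate, so the amide base or the liberated allyl alkoxide can add and expel the ring B phenoxide. The E geometry at a5=a6 is required for closure and can be lost through the a1 enolate. C-acylation to make A3 competes with O-acylation.
- Comparison: the chosen cascade is neutral and thermal with regiochemistry set by alkyne polarity; this one passes through polyanions next to a leaving group. Both give the same ring A pattern.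

Alternative 3: The cut removes the lactone carbonyl carbon, at a1–C(acyl) and C(acyl)–O(b6). Aryl iodide A5 (a1–I, b6-OH free, b3 oxygen as TBS ether) would react under CO with Pd(OAc)2 and Xantphos: oxidative addition of zerovalent palladium into a1–I, CO insertion, and capture of the acylpalladium by the b6 phenol would give lactone A6, one desilylation from the target.
- In its favour: one step replaces formylation, oxidation and lactonisation, which is better by about two steps at the end, and no free acid coexists with a hydroquinone.
- Equal: it needs the same diaryl ether and ring A core, so it is an alternative end-game that could follow step 10, not a rival ring construction.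
- Against it: zerovalent palladium cleaves allyl ethers, so b3 and b6 would need different groups from the start, which adds early steps and forfeits the symmetry used in steps 1–3. The a1–I bond lies between a hydroxyl and an aryloxy group on a very electron-rich ring, where oxidative addition is slow and loss of iodine competes. The acylpalladium can also be intercepted by the prenyl or chromene alkenes. The a1 formyl group of the chosen plan also differentiates the a2 and a4 hydroxyls, a role iodine cannot play.
- Comparison: mechanistically sound in type but demanding on this substrate; shorter at the end, longer at the start.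

Key step: step 10

Remarks on the chemistry (assumptions):
- ArB stands for 5,8-bis(allyloxy)-2,2-dimethyl-2H-chromen-6-yl, which is ring B with its pyran, bound through b1.
- The atom map of the benzannulation was re-derived (ketene carbon to a2, alkyne carbons to a3 and a4, aryloxy carbon to a6, ring CH2 to a1) and agrees with the target. No structure needed correction.
- Two design changes are made on the way to 15. O-Allylation is done on the quinone before reduction, so the quinone distinguishes the b3/b6 oxygens from the b1/b4 oxygens. Commercial 3-chloro-3-methylbut-1-yne (4) serves as the dimethylpropargyl donor in place of the free alcohol.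
- Allyl is kept for b3 and b6 because it survives n-BuLi at −78 °C, ketene, 110–140 °C, fluoride and chlorite, and leaves under neutral conditions.
- Ketene gas is assumed to come from an acetone-pyrolysis generator and is passed into the flask.

**Step 1**
Reactants: 1 2,5-dihydroxy-1,4-benzoquinone
Product: 2 2,5-bis(allyloxy)-1,4-benzoquinone
Conditions: allyl alcohol (solvent), BF3·OEt2 (cat.), rt
Reagents that add atoms: allyl alcohol, C=CCO
Why: Acid-catalysed vinylogous esterification, since the two hydroxyls of 1 are vinylogous acid OH groups and exchange with the alcohol; room temperature keeps the allyloxyquinone below its Claisen threshold.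

**Step 2**
Reactants: 2 2,5-bis(allyloxy)-1,4-benzoquinone
Product: 3 2,5-bis(allyloxy)benzene-1,4-diol
Conditions: Na2S2O4, EtOAc/H2O, rt, argon
Reagents that add atoms: none
Why: Dithionite reduction of the quinone to the hydroquinone; the allyl ethers are inert and the air-sensitive diol is used directly.

**Step 3**
Reactants: 3 2,5-bis(allyloxy)benzene-1,4-diol; 4 3-chloro-3-methylbut-1-yne
Product: 5 2,5-bis(allyloxy)-4-[(2-methylbut-3-yn-2-yl)oxy]phenol
Conditions: 4 (0.6 equiv), DBU, CuCl (cat.), MeCN, 0 °C, argon; unreacted 3 recovered
Reagents that add atoms: none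
Why: Copper-catalysed propargylic etherification through a copper allenylidene gives the tertiary aryl propargyl ether; 3 is C2-symmetric, so this is a statistical mono-etherification run with a deficit of 4.

**Step 4**
Reactants: 5 2,5-bis(allyloxy)-4-[(2-methylbut-3-yn-2-yl)oxy]phenol
Product: 8 5,8-bis(allyloxy)-2,2-dimethyl-2H-chromen-6-ol, via allenylphenol 6 (not isolated), via ortho-quinone methide 7 (not isolated)
Conditions: xylenes, 130 °C, argon
Reagents that add atoms: none
Why: Aromatic propargyl Claisen rearrangement to 6, 1,5-hydrogen shift to 7 and oxa-6π electrocyclisation; b5 is the only free carbon ortho to the ether oxygen, and tertiary propargyl ethers rearrange well below the temperature that aryl allyl ethers need.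

**Step 5**
Reactants: 8 5,8-bis(allyloxy)-2,2-dimethyl-2H-chromen-6-ol; 9 trichloroethylene
Product: 11 5,8-bis(allyloxy)-6-{[(E)-1,2-dichlorovinyl]oxy}-2,2-dimethyl-2H-chromene, via dichloroacetylene 10 (not isolated)
Conditions: K2CO3, DMF, 60 °C, argon
Reagents that add atoms: none
Why: Base-induced dehydrochlorination of 9 gives 10 at low concentration and anti addition of the phenoxide of 8 gives the (E)-dichlorovinyl ether, the established entry to ynol ethers from hydroxyl compounds; toxic 10 is never isolated.

**Step 6**
Reactants: 11 5,8-bis(allyloxy)-6-{[(E)-1,2-dichlorovinyl]oxy}-2,2-dimethyl-2H-chromene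
Product: 14 5,8-bis(allyloxy)-6-(ethynyloxy)-2,2-dimethyl-2H-chromene, via chloroethynyl ether 12 (not isolated), via lithium aryloxyacetylide 13 (not isolated)
Conditions: n-BuLi (2.3 equiv), THF, −78 → −40 °C; then H2O, −78 °C
Reagents that add atoms: none
Why: Dehydrochlorination by the first equivalent of n-BuLi gives 12, chlorine–lithium exchange by the second gives 13, and protonation gives the terminal aryl ynol ether; at −78 °C the allyl ethers and the chromene are not metalated, and 14 is used at once because aryl ynol ethers hydrate and polymerise on storage.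

**Step 7**
Reactants: 14 5,8-bis(allyloxy)-6-(ethynyloxy)-2,2-dimethyl-2H-chromene
Product: 15 3-(ArB-oxy)cyclobut-2-en-1-one
Conditions: ketene (excess, gas), CH2Cl2, −20 °C → rt
Reagents that add atoms: ketene, C=C=O
Why: Ketene–ynol ether [2+2] cycloaddition, the unsubstituted alkyne carbon bonding to the ketene carbonyl carbon, as in the preparation of 3-alkoxycyclobutenones from alkoxyacetylenes; 15 is a vinylogous aryl ester and is isolated without aqueous base.

**Step 8**
Reactants: 16 4-methylpent-3-enoic acid
Product: 17 methyl 4-methylpent-3-enoate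
Conditions: MeI, K2CO3, DMF, rt
Reagents that add atoms: iodomethane, CI
Why: Carboxylate O-alkylation; the non-acidic conditions avoid migration of the β,γ-double bond into conjugation.

**Step 9**
Reactants: 17 methyl 4-methylpent-3-enoate
Product: 20 triisopropyl[(5-methylhex-4-en-1-yn-1-yl)oxy]silane, via lithium dibromoenolate 18 (not isolated), via lithium ynolate 19 (not isolated)
Conditions: CH2Br2, LiTMP (2.2 equiv), THF, −78 °C; then n-BuLi, −78 °C → rt; then TIPSCl, −78 → 0 °C
Reagents that add atoms: dibromomethane, BrCBr; chlorotriisopropylsilane, CC(C)[Si](Cl)(C(C)C)C(C)C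
Why: Kowalski ester homologation stopped at the ynolate: LiCHBr2 adds to the ester, enolate 18 undergoes bromine–lithium exchange and 1,2-shift of the prenyl group to the carbenoid carbon to give 19, and the bulky chlorosilane silylates on oxygen. The ester carbonyl carbon becomes the oxygen-bearing alkyne carbon (future a4) and the CH2Br2 carbon the prenyl-bearing one (future a3).

**Step 10**
Reactants: 15 3-(ArB-oxy)cyclobut-2-en-1-one; 20 triisopropyl[(5-methylhex-4-en-1-yn-1-yl)oxy]silane
Product: 24 5-(ArB-oxy)-2-(3-methylbut-2-en-1-yl)-3-[(triisopropylsilyl)oxy]phenol, via vinylketene 21 (not isolated), via vinylcyclobutenone 22 (not isolated), via dienylketene 23 (not isolated)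
Conditions: 20 (1.5 equiv), PhMe, 80 → 110 °C, argon
Reagents that add atoms: none
Why: Heating opens 15 by 4π electrocyclic ring opening to the 3-aryloxy vinylketene 21. Its ketene C=C adds across the electron-rich alkyne of 20 in a [2+2] cycloaddition, the prenyl-bearing alkyne carbon (the nucleophilic terminus, β to oxygen) bonding to the ketene carbonyl carbon, which forms a2–a3 and a4–a5 in 22. A second 4π opening gives dienylketene 23, which closes ring A by thermal disrotatory 6π electrocyclisation (a1–a2) and enolises to the phenol. The closest known reaction type is the Danheiser benzannulation of cyclobutenones with siloxyalkynes, which gives resorcinol monosilyl ethers of this pattern. No stereocentre is created, and the racemic sp3 carbon of 22 is lost on aromatisation. The selectivity needed is the orientation of the ketene–alkyne [2+2], secured by the polarisation of the siloxyalkyne; the position of the ether oxygen on a6 is secured by the aryloxy group sitting on C3 of the cyclobutenone. The excess of 20 is meant to suppress acylation of the product phenol by 21, and allyl ethers, chromene and silyl ether should be inert at these temperatures.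

**Step 11**
Reactants: 24 5-(ArB-oxy)-2-(3-methylbut-2-en-1-yl)-3-[(triisopropylsilyl)oxy]phenol
Product: 25 6-(ArB-oxy)-2-hydroxy-3-(3-methylbut-2-en-1-yl)-4-[(triisopropylsilyl)oxy]benzaldehyde
Conditions: MgCl2, Et3N, (CH2O)n, MeCN, 80 °C
Reagents that add atoms: paraformaldehyde (formaldehyde), C=O
Why: Casnati–Skattebøl ortho-formylation: the magnesium phenoxide delivers formaldehyde to a1, the only free position ortho to the a2 hydroxyl, and a second formaldehyde oxidises the benzylic alkoxide by hydride transfer; a5 (para) is not attacked and ring B has no free phenol.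

**Step 12**
Reactants: 25 6-(ArB-oxy)-2-hydroxy-3-(3-methylbut-2-en-1-yl)-4-[(triisopropylsilyl)oxy]benzaldehyde
Product: 26 6-(ArB-oxy)-2,4-dihydroxy-3-(3-methylbut-2-en-1-yl)benzaldehyde
Conditions: TBAF, AcOH, THF, 0 °C
Reagents that add atoms: none
Why: Fluoride cleavage of the aryl silyl ether, buffered with acetic acid so that the aldehyde and the aryl ethers are not exposed to strongly basic phenoxide.

**Step 13**
Reactants: 26 6-(ArB-oxy)-2,4-dihydroxy-3-(3-methylbut-2-en-1-yl)benzaldehyde; 4 3-chloro-3-methylbut-1-yne
Product: 27 6-(ArB-oxy)-2-hydroxy-3-(3-methylbut-2-en-1-yl)-4-[(2-methylbut-3-yn-2-yl)oxy]benzaldehyde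
Conditions: 4, DBU, CuCl (cat.), MeCN, 0 °C
Reagents that add atoms: none
Why: Copper-catalysed propargylic etherification; the a2 hydroxyl is hydrogen-bonded to the a1 formyl group and flanked on both sides, so the more acidic, unchelated a4 hydroxyl para to the aldehyde should react.

**Step 14**
Reactants: 27 6-(ArB-oxy)-2-hydroxy-3-(3-methylbut-2-en-1-yl)-4-[(2-methylbut-3-yn-2-yl)oxy]benzaldehyde
Product: 30 5-(ArB-oxy)-7-hydroxy-2,2-dimethyl-8-(3-methylbut-2-en-1-yl)-2H-chromene-6-carbaldehyde, via allenylphenol 28 (not isolated), via ortho-quinone methide 29 (not isolated)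
Conditions: o-xylene, 140 °C, argon
Reagents that add atoms: none
Why: Propargyl Claisen rearrangement to a5 (a3 is blocked by prenyl), 1,5-hydrogen shift and oxa-6π closure give the second 2,2-dimethylchromene; the temperature is held below that at which the b3 allyl ether, with its free ortho position b2, would rearrange.

**Step 15**
Reactants: 30 5-(ArB-oxy)-7-hydroxy-2,2-dimethyl-8-(3-methylbut-2-en-1-yl)-2H-chromene-6-carbaldehyde
Product: 31 5-(ArB-oxy)-7-hydroxy-2,2-dimethyl-8-(3-methylbut-2-en-1-yl)-2H-chromene-6-carboxylic acid
Conditions: NaClO2, NaH2PO4, 2-methylbut-2-ene (large excess), t-BuOH/THF/H2O, 0 °C → rt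
Reagents that add atoms: sodium chlorite, [Na+].[O-]Cl=O
Why: Pinnick oxidation; chlorite oxidises the aldehyde selectively, and the hypochlorous acid formed is scavenged by the excess alkene so that prenyl, chromene and allyl alkenes and the electron-rich b2 position are not chlorinated.

**Step 16**
Reactants: 31 5-(ArB-oxy)-7-hydroxy-2,2-dimethyl-8-(3-methylbut-2-en-1-yl)-2H-chromene-6-carboxylic acid
Product: 32 5-[(5,8-dihydroxy-2,2-dimethyl-2H-chromen-6-yl)oxy]-7-hydroxy-2,2-dimethyl-8-(3-methylbut-2-en-1-yl)-2H-chromene-6-carboxylic acid
Conditions: Pd(PPh3)4 (cat.), morpholine, degassed THF, rt, argon; acidic work-up under argon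
Reagents that add atoms: none
Why: Tsuji–Trost deallylation: zerovalent palladium ionises both aryl allyl ethers to π-allyl complexes that morpholine intercepts, leaving prenyl, chromenes and the acid untouched; the hydroquinone product is kept under argon and carried on at once.

**Step 17**
Reactants: 32 5-[(5,8-dihydroxy-2,2-dimethyl-2H-chromen-6-yl)oxy]-7-hydroxy-2,2-dimethyl-8-(3-methylbut-2-en-1-yl)-2H-chromene-6-carboxylic acid
Product: 33 garcinisidone D
Conditions: DCC, CH2Cl2/THF (high dilution), 0 °C → rt, argon
Reagents that add atoms: none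
Why: Carbodiimide-mediated lactonisation; only the b6 hydroxyl, ortho to the ether bridge, can reach the activated a1 carboxyl (seven-membered ring), the b3 hydroxyl being para-disposed, and dilution disfavours intermolecular esters. The target is achiral, so no stereocentre needs to be set.

**Compound list**

1 | 2,5-dihydroxy-1,4-benzoquinone | O=C1C=C(O)C(=O)C=C1O | starting material
2 | 2,5-bis(allyloxy)-1,4-benzoquinone | O=C1C=C(OCC=C)C(=O)C=C1OCC=C | intermediate
3 | 2,5-bis(allyloxy)benzene-1,4-diol | Oc1cc(OCC=C)c(O)cc1OCC=C | intermediate
4 | 3-chloro-3-methylbut-1-yne | CC(C)(Cl)C#C | starting material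
5 | 2,5-bis(allyloxy)-4-[(2-methylbut-3-yn-2-yl)oxy]phenol | Oc1cc(OCC=C)c(OC(C)(C)C#C)cc1OCC=C | intermediate
6 | 2,5-bis(allyloxy)-3-(3-methylbuta-1,2-dien-1-yl)benzene-1,4-diol (formed in the flask) | Oc1cc(OCC=C)c(O)c(C=C=C(C)C)c1OCC=C | intermediate
7 | 2,5-bis(allyloxy)-4-hydroxy-6-(3-methylbut-2-en-1-ylidene)cyclohexa-2,4-dien-1-one (formed in the flask) | O=C1C(OCC=C)=CC(O)=C(OCC=C)C1=CC=C(C)C | intermediate
8 | 5,8-bis(allyloxy)-2,2-dimethyl-2H-chromen-6-ol | Oc1cc(OCC=C)c2OC(C)(C)C=Cc2c1OCC=C | intermediate
9 | trichloroethylene | ClC=C(Cl)Cl | starting material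
10 | dichloroacetylene (formed in the flask) | ClC#CCl | intermediate
11 | 5,8-bis(allyloxy)-6-{[(E)-1,2-dichlorovinyl]oxy}-2,2-dimethyl-2H-chromene | Cl/C=C(Cl)\Oc1cc(OCC=C)c2OC(C)(C)C=Cc2c1OCC=C | intermediate
12 | 5,8-bis(allyloxy)-6-[(chloroethynyl)oxy]-2,2-dimethyl-2H-chromene (formed in the flask) | ClC#COc1cc(OCC=C)c2OC(C)(C)C=Cc2c1OCC=C | intermediate
13 | lithium (ArB-oxy)acetylide (formed in the flask) | [Li]C#COc1cc(OCC=C)c2OC(C)(C)C=Cc2c1OCC=C | intermediate
14 | 5,8-bis(allyloxy)-6-(ethynyloxy)-2,2-dimethyl-2H-chromene | C#COc1cc(OCC=C)c2OC(C)(C)C=Cc2c1OCC=C | intermediate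
15 | 3-(ArB-oxy)cyclobut-2-en-1-one | O=C1CC(Oc2cc(OCC=C)c3OC(C)(C)C=Cc3c2OCC=C)=C1 | intermediate
16 | 4-methylpent-3-enoic acid | CC(C)=CCC(=O)O | starting material
17 | methyl 4-methylpent-3-enoate | CC(C)=CCC(=O)OC | intermediate
18 | lithium 1,1-dibromo-5-methylhexa-1,4-dien-2-olate (formed in the flask) | [Li]OC(=C(Br)Br)CC=C(C)C | intermediate
19 | lithium 5-methylhex-4-en-1-yn-1-olate (formed in the flask) | [Li]OC#CCC=C(C)C | intermediate
20 | triisopropyl[(5-methylhex-4-en-1-yn-1-yl)oxy]silane | CC(C)=CCC#CO[Si](C(C)C)(C(C)C)C(C)C | intermediate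
21 | 3-(ArB-oxy)buta-1,3-dien-1-one, the vinylketene (formed in the flask) | O=C=CC(=C)Oc1cc(OCC=C)c2OC(C)(C)C=Cc2c1OCC=C | intermediate
22 | 4-[1-(ArB-oxy)vinyl]-2-(3-methylbut-2-en-1-yl)-3-[(triisopropylsilyl)oxy]cyclobut-2-en-1-one, racemic (formed in the flask) | O=C1C(CC=C(C)C)=C(O[Si](C(C)C)(C(C)C)C(C)C)C1C(=C)Oc2cc(OCC=C)c3OC(C)(C)C=Cc3c2OCC=C | intermediate
23 | (3E)-5-(ArB-oxy)-2-(3-methylbut-2-en-1-yl)-3-[(triisopropylsilyl)oxy]hexa-1,3,5-trien-1-one, ketene and aryloxyvinyl termini cis (formed in the flask) | O=C=C(CC=C(C)C)/C(O[Si](C(C)C)(C(C)C)C(C)C)=C\C(=C)Oc1cc(OCC=C)c2OC(C)(C)C=Cc2c1OCC=C | intermediate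
24 | 5-(ArB-oxy)-2-(3-methylbut-2-en-1-yl)-3-[(triisopropylsilyl)oxy]phenol | CC(C)=CCc1c(O)cc(Oc2cc(OCC=C)c3OC(C)(C)C=Cc3c2OCC=C)cc1O[Si](C(C)C)(C(C)C)C(C)C | intermediate
25 | 6-(ArB-oxy)-2-hydroxy-3-(3-methylbut-2-en-1-yl)-4-[(triisopropylsilyl)oxy]benzaldehyde | CC(C)=CCc1c(O)c(C=O)c(Oc2cc(OCC=C)c3OC(C)(C)C=Cc3c2OCC=C)cc1O[Si](C(C)C)(C(C)C)C(C)C | intermediate
26 | 6-(ArB-oxy)-2,4-dihydroxy-3-(3-methylbut-2-en-1-yl)benzaldehyde | CC(C)=CCc1c(O)c(C=O)c(Oc2cc(OCC=C)c3OC(C)(C)C=Cc3c2OCC=C)cc1O | intermediate
27 | 6-(ArB-oxy)-2-hydroxy-3-(3-methylbut-2-en-1-yl)-4-[(2-methylbut-3-yn-2-yl)oxy]benzaldehyde | CC(C)=CCc1c(O)c(C=O)c(Oc2cc(OCC=C)c3OC(C)(C)C=Cc3c2OCC=C)cc1OC(C)(C)C#C | intermediate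
28 | 6-(ArB-oxy)-2,4-dihydroxy-5-(3-methylbuta-1,2-dien-1-yl)-3-(3-methylbut-2-en-1-yl)benzaldehyde (formed in the flask) | CC(C)=CCc1c(O)c(C=O)c(Oc2cc(OCC=C)c3OC(C)(C)C=Cc3c2OCC=C)c(C=C=C(C)C)c1O | intermediate
29 | 2-(ArB-oxy)-6-hydroxy-5-(3-methylbut-2-en-1-yl)-3-(3-methylbut-2-en-1-ylidene)-4-oxocyclohexa-1,5-diene-1-carbaldehyde (formed in the flask) | O=C1C(CC=C(C)C)=C(O)C(C=O)=C(Oc2cc(OCC=C)c3OC(C)(C)C=Cc3c2OCC=C)C1=CC=C(C)C | intermediate
30 | 5-(ArB-oxy)-7-hydroxy-2,2-dimethyl-8-(3-methylbut-2-en-1-yl)-2H-chromene-6-carbaldehyde | CC(C)=CCc1c(O)c(C=O)c(Oc2cc(OCC=C)c3OC(C)(C)C=Cc3c2OCC=C)c4c1OC(C)(C)C=C4 | intermediate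
31 | 5-(ArB-oxy)-7-hydroxy-2,2-dimethyl-8-(3-methylbut-2-en-1-yl)-2H-chromene-6-carboxylic acid | CC(C)=CCc1c(O)c(C(=O)O)c(Oc2cc(OCC=C)c3OC(C)(C)C=Cc3c2OCC=C)c4c1OC(C)(C)C=C4 | intermediate
32 | 5-[(5,8-dihydroxy-2,2-dimethyl-2H-chromen-6-yl)oxy]-7-hydroxy-2,2-dimethyl-8-(3-methylbut-2-en-1-yl)-2H-chromene-6-carboxylic acid | CC(C)=CCc1c(O)c(C(=O)O)c(Oc2cc(O)c3OC(C)(C)C=Cc3c2O)c4c1OC(C)(C)C=C4 | intermediate
33 | garcinisidone D (achiral) | CC(C)=CCc1c(O)c2c(c3c1OC(C)(C)C=C3)Oc1cc(O)c3c(c1OC2=O)C=CC(C)(C)O3 | target

**Step count and risk**

Total steps: 17. Longest linear sequence: 15 steps (steps 1–7 and 10–17); steps 8–9 form the short branch.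

Least certain steps:

Step 10 (key step). The push–pull cyclobutenone may open slowly, so that decomposition of the vinylogous aryl ester competes, and the product phenol may be acylated by the vinylketene, consuming a second equivalent of 15. The fallback sets out from 8 and returns to the route at 26, making the diaryl ether by copper coupling while the ring A carbon para to prenyl still has two hydrogen neighbours. Resorcinol is converted with MOMCl and i-Pr2NEt into 1,3-bis(methoxymethoxy)benzene F1. Lithiation between the two acetal oxygens (n-BuLi, THF, 0 °C), transmetalation with CuBr·SMe2 and prenyl bromide give 1,3-bis(methoxymethoxy)-2-(3-methylbut-2-en-1-yl)benzene F2. Sterically controlled C–H borylation ([Ir(OMe)(cod)]2, 4,4′-di-tert-butyl-2,2′-bipyridine, B2pin2) at the only C–H without an ortho neighbour gives 2-[3,5-bis(methoxymethoxy)-4-(3-methylbut-2-en-1-yl)phenyl]-4,4,5,5-tetramethyl-1,3,2-dioxaborolane F3. Chan–Lam coupling with 8 (Cu(OAc)2, pyridine, B(OH)3, air, MeCN) gives 5,8-bis(allyloxy)-6-[3,5-bis(methoxymethoxy)-4-(3-methylbut-2-en-1-yl)phenoxy]-2,2-dimethyl-2H-chromene F4. Mild acid methanolysis (dilute HCl, MeOH) gives 5-(ArB-oxy)-2-(3-methylbut-2-en-1-yl)benzene-1,3-diol F5. Its two positions ortho to hydroxyl and next to the ether are equivalent by symmetry, so the magnesium-mediated formylation of step 11 applied to it should give 26 directly.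

Step 7 (with step 6). Dimerisation of ketene may outrun cycloaddition to the aryl ynol ether, and the ynol ether or the product may suffer hydrolytic loss of the aryloxy group on handling. The fallback sets out from 14 and returns at 15. Dichloroketene, generated in the flask from Cl3CCOCl and Zn(Cu) in Et2O/DME, is more electrophilic and should add to 14 to give 3-(ArB-oxy)-4,4-dichlorocyclobut-2-en-1-one F6. Reductive dechlorination (Zn, AcOH, TMEDA, EtOH, 0 °C) then gives 15.

Step 9. The lithium amide or the carbenoid may deprotonate the doubly activated α-position of the β,γ-unsaturated ester instead of adding to the carbonyl, leading to self-condensation or to conjugation of the alkene. The fallback sets out from 17 and returns at 20 by way of the same ynolate 19. DIBAL-H at −78 °C gives 4-methylpent-3-enal F7. Colvin rearrangement with lithiated TMSCHN2 (THF, −78 °C → rt) gives 5-methylhex-4-en-1-yne F8. Lithiation with n-BuLi and oxidation of the acetylide carbon with LiOOt-Bu (from t-BuOOH and LiHMDS) gives 19, which is silylated with TIPSOTf to 20.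

Step 14. Claisen rearrangement of the b3 allyl ether into b2 may compete at the temperature the formyl-bearing propargyl ether needs. The fallback sets out from 26 and returns at 30, bypassing 27: condensation with 3-methylbut-2-enal and ethylenediammonium diacetate (cat.) in toluene at 110 °C (iminium-mediated attack at a5, then oxa-6π closure; a3 is blocked). This fallback makes no new compound (F0).

Step 17 (with step 16). The free hydroquinone acid 32 may oxidise to a quinone in air, and intermolecular esterification at the b3 hydroxyl may compete with ring closure. The fallback sets out from 31 and returns at 33; it activates the acid before the phenols are unmasked, so the b6 phenoxide is captured as it forms. DCC and C6F5OH convert 31 into the pentafluorophenyl ester of 31 F9. Pd(PPh3)4 with PhSiH3 in degassed THF removes both allyl groups to give the pentafluorophenyl ester of 32 F10, which is not isolated. Adding i-Pr2NEt at high dilution should close the lactone to 33.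

**Further compounds**

F1 | step 10 | 1,3-bis(methoxymethoxy)benzene | COCOc1cccc(OCOC)c1
F2 | step 10 | 1,3-bis(methoxymethoxy)-2-(3-methylbut-2-en-1-yl)benzene | COCOc1cccc(OCOC)c1CC=C(C)C
F3 | step 10 | 2-[3,5-bis(methoxymethoxy)-4-(3-methylbut-2-en-1-yl)phenyl]-4,4,5,5-tetramethyl-1,3,2-dioxaborolane | COCOc1cc(B2OC(C)(C)C(C)(C)O2)cc(OCOC)c1CC=C(C)C
F4 | step 10 | 5,8-bis(allyloxy)-6-[3,5-bis(methoxymethoxy)-4-(3-methylbut-2-en-1-yl)phenoxy]-2,2-dimethyl-2H-chromene | COCOc1cc(Oc2cc(OCC=C)c3OC(C)(C)C=Cc3c2OCC=C)cc(OCOC)c1CC=C(C)C
F5 | step 10 | 5-(ArB-oxy)-2-(3-methylbut-2-en-1-yl)benzene-1,3-diol | CC(C)=CCc1c(O)cc(Oc2cc(OCC=C)c3OC(C)(C)C=Cc3c2OCC=C)cc1O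
F6 | step 7 | 3-(ArB-oxy)-4,4-dichlorocyclobut-2-en-1-one | O=C1C=C(Oc2cc(OCC=C)c3OC(C)(C)C=Cc3c2OCC=C)C1(Cl)Cl
F7 | step 9 | 4-methylpent-3-enal | CC(C)=CCC=O
F8 | step 9 | 5-methylhex-4-en-1-yne | CC(C)=CCC#C
F0 | step 14 | none | none
F9 | step 17 | pentafluorophenyl 5-(ArB-oxy)-7-hydroxy-2,2-dimethyl-8-(3-methylbut-2-en-1-yl)-2H-chromene-6-carboxylate | CC(C)=CCc1c(O)c(C(=O)Oc5c(F)c(F)c(F)c(F)c5F)c(Oc2cc(OCC=C)c3OC(C)(C)C=Cc3c2OCC=C)c4c1OC(C)(C)C=C4
F10 | step 17 | pentafluorophenyl 5-[(5,8-dihydroxy-2,2-dimethyl-2H-chromen-6-yl)oxy]-7-hydroxy-2,2-dimethyl-8-(3-methylbut-2-en-1-yl)-2H-chromene-6-carboxylate | CC(C)=CCc1c(O)c(C(=O)Oc5c(F)c(F)c(F)c(F)c5F)c(Oc2cc(O)c3OC(C)(C)C=Cc3c2O)c4c1OC(C)(C)C=C4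
A1 | alternative 1 | 7-[(tert-butyldimethylsilyl)oxy]-5-[(8-hydroxy-2,2-dimethyl-2H-chromen-6-yl)oxy]-2,2-dimethyl-8-(3-methylbut-2-en-1-yl)-2H-chromene-6-carboxylic acid | CC(C)=CCc1c(O[Si](C)(C)C(C)(C)C)c(C(=O)O)c(Oc2cc(O)c3OC(C)(C)C=Cc3c2)c4c1OC(C)(C)C=C4
A2 | alternative 1 | garcinisidone D a2-O-tert-butyldimethylsilyl ether | CC(C)=CCc1c(O[Si](C)(C)C(C)(C)C)c2c(c3c1OC(C)(C)C=C3)Oc1cc(O)c3c(c1OC2=O)C=CC(C)(C)O3
A3 | alternative 2 | diallyl (2E)-3-(ArB-oxy)-4-(5-methylhex-4-enoyl)pent-2-enedioate (racemic at C4) | C=CCOC(=O)/C=C(/Oc1cc(OCC=C)c2OC(C)(C)C=Cc2c1OCC=C)C(C(=O)OCC=C)C(=O)CCC=C(C)C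
A4 | alternative 2 | allyl 6-(ArB-oxy)-2,4-dihydroxy-3-(3-methylbut-2-en-1-yl)benzoate | CC(C)=CCc1c(O)cc(Oc2cc(OCC=C)c3OC(C)(C)C=Cc3c2OCC=C)c(C(=O)OCC=C)c1O
A5 | alternative 3 | 5-({8-[(tert-butyldimethylsilyl)oxy]-5-hydroxy-2,2-dimethyl-2H-chromen-6-yl}oxy)-6-iodo-2,2-dimethyl-8-(3-methylbut-2-en-1-yl)-2H-chromen-7-ol | CC(C)=CCc1c(O)c(I)c(Oc2cc(O[Si](C)(C)C(C)(C)C)c3OC(C)(C)C=Cc3c2O)c4c1OC(C)(C)C=C4
A6 | alternative 3 | garcinisidone D b3-O-tert-butyldimethylsilyl ether | CC(C)=CCc1c(O)c2c(c3c1OC(C)(C)C=C3)Oc1cc(O[Si](C)(C)C(C)(C)C)c3c(c1OC2=O)C=CC(C)(C)O3
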